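The numbers in the tables come from a simulation for an exercise.

You get no constants for this flask, so start from the charges.

| setting | alder | cedar | elm | flask |
|---|---|---|---|---|
| substrate | 0.010 M | 0.015 M | 0.020 M | 0.020 M |
| partner | 0.024 M | 0.024 M | 0.048 M | 0.0240 M |
| free catalyst | 0.20 mM | 0.20 mM | 0.20 mM | 0.20 mM |
| impurity | 0.13 mM | 0.13 mM | 0.13 mM | 0.13 mM |
| remark | run made earlier | run made earlier | run made earlier |  |
| time |  |  |  | 15 h |

| run | time / h | substrate / % | target / % | catalyst intermediate C / % | catalyst intermediate D / % |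
|---|---|---|---|---|---|
| alder | 1.00 | 95.1 | 4.1 | 0 | 0.4 |
| alder | 2.00 | 90.6 | 9.1 | 0.1 | 0.6 |
| alder | 3.00 | 86.3 | 12.4 | 0 | 0.2 |
| alder | 6.00 | 77.2 | 23.3 | 0 | 0 |
| alder | 12.0 | 61.5 | 38.5 | 0.1 | 0 |
| cedar | 2.50 | 91.7 | 7.8 | 0.1 | 0.2 |
| cedar | 5.00 | 85.1 | 14.6 | 0 | 0 |
| cedar | 8.00 | 78.5 | 20.7 | 0.3 | 0.6 |
| cedar | 10.0 | 74.7 | 24.5 | 0.2 | 0.4 |
| cedar | 12.0 | 71.2 | 28.6 | 0 | 0 |
| elm | 2.50 | 92.0 | 7.5 | 0.1 | 0.6 |
| elm | 5.00 | 86.1 | 13.6 | 0 | 0 |
| elm | 8.00 | 79.4 | 20.0 | 0 | 0 |
| elm | 10.0 | 75.3 | 24.6 | 0.4 | 0 |
| elm | 12.0 | 71.2 | 27.8 | 0 | 0.4 |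

(standard deviation of a reading: 0.3 percentage points)



* the largest share of what was charged as substrate, at 15 h belongs to (catalyst intermediate C / substrate / target / catalyst intermediate D)
* the largest share itself, whichever of these holds it, in percent of the substrate charged

Impurity has the same charge in alder, cedar, elm and the flask, and so has free catalyst. Divide the first by the second and you get 65.0%, the poison fraction: the share of the catalyst that the impurity can remove if it takes it one for one. That share stands below one whole, so the impurity should be the limiting reagent of this loss, and 35.0% of the catalyst should keep working.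

Elm shows the slowing. Its substrate drops 8 percentage points in the first 2.50 h but 4.1 points in the last 2.00 h. As read, with the scatter of the readings, its rate has come down to 64.1% of the early rate, still above that remainder, so expect more slowing.

My own reckoning carries elm's last slope to 15 h, which leaves 65.1% substrate. But the flask has half of elm's partner, so I take that as the low side.

The forecast says substrate at 73%, above my low side, and of the slowing: “This suggests catalyst decay or product inhibition.”

The flask gives substrate at 73.5%.

catalyst intermediate D → free catalyst + target (k = 10.1 h⁻¹); partner → decomposition product (k = 4.38 × 10⁻⁵ h⁻¹); catalyst intermediate A → by-product + catalyst intermediate B (k = 14.7 h⁻¹); substrate + catalyst intermediate B → catalyst intermediate C (k = 994 M⁻¹ h⁻¹); free catalyst + impurity → spent catalyst (k = 8230 M⁻¹ h⁻¹); catalyst intermediate C → catalyst intermediate D (k = 17.5 h⁻¹); partner + free catalyst → catalyst intermediate A (k = 964 M⁻¹ h⁻¹) At 15.0 h the flask holds 57.4% of its catalyst as spent catalyst, with 11.7% of its impurity left. At 150 h the flask's spent catalyst stands at 65.0%, the poison fraction of 65.0% again. In a neighbour flask the answer changes: with free catalyst at 8.0 × 10⁻⁴ M the poison fraction is 16.2%, spent catalyst reaches 16.2%, and at 15.0 h target holds 97.7%.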